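The earlier runs and the new flask are calculated from invented constants, noise included.

Late in the dusk run, at 2.50 min, the books on the solid substrate charged read: 48.7% still solid, 7.2% turned by the enzyme into target, and the remainder, 44.1%, dissolved as starting material, which is 8.82 mM.

| flask | solid substrate | enzyme | remark | time |
|---|---|---|---|---|
| winter | 20 mM | 0.005 mol% | run made earlier |  |
| dusk | 20 mM | 0.02 mol% | run made earlier |  |
| noon | 30 mM | 0.01 mol% | run made earlier |  |
| flask | 20 mM | 0.01 mol% |  | 2.5 min |

| run | time / min | target / % | solid substrate / % |
|---|---|---|---|
| winter | 0.200 | 0.1 | 91.5 |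
| winter | 0.667 | 0.3 | 76.9 |
| winter | 1.00 | 0.6 | 68.8 |
| winter | 1.50 | 1.4 | 60.8 |
| winter | 2.50 | 1.5 | 51.2 |
| winter | 3.00 | 2.6 | 47.7 |
| dusk | 0.200 | 0 | 92.0 |
| dusk | 0.667 | 0 | 76.3 |
| dusk | 1.00 | 0.8 | 69.0 |
| dusk | 1.50 | 1.8 | 59.6 |
| dusk | 2.50 | 7.2 | 48.7 |
| dusk | 3.00 | 10.6 | 44.5 |
| noon | 0.667 | 0.5 | 84.1 |
| noon | 1.33 | 0.5 | 75.2 |
| noon | 2.00 | 2.0 | 69.4 |
| noon | 2.50 | 4.2 | 65.6 |
| noon | 3.00 | 6.3 | 64.3 |

(readings scatter by 0.5 percentage points)

- as a solid, counted per litre of solution: solid substrate
- what was read earlier has a scatter of 0.5 percentage points, one standard deviation
- steps under discussion: starting material + enzyme -> target + enzyme; solid substrate <-> starting material; enzyme + target -> spent catalyst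
- at the start none of the solid substrate is in solution

- Thursday's: doubling the solubility of the solid substrate, all else as stated
- Saturday's: doubling the dissolution coefficient of the solid substrate, all else as stated
- Friday's: doubling the amount of enzyme, all else as stated

1. target at 2.5 min, in percent of the solid substrate charged
2. the change that raises the amount of target at 2.5 min, in percent of the solid substrate charged most ("none" if none brings more than 2 percentage points) (Thursday's / Saturday's / Friday's / none)
3. amount of target at 2.5 min, in percent of the solid substrate charged, after Thursday's

At that time the same entries leave 9.46 mM dissolved in the winter run and 9.06 mM in the noon run, although noon was charged with 30 mM and winter with 20 mM. The enzyme in these runs therefore meets much the same solution, and the target entry can be divided by the enzyme loading. Winter gives 300, dusk 360 and noon 420. These are readings with a scatter of 0.5 percentage points, which weighs most on winter, the run with the lowest loading. Summed target over summed loading gives the turnover number at 2.5 min, 369, the target formed per enzyme charged by that time.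

For the flask, at 0.01 mol%, this reckoning gives 3.69% of target. Friday's, by the same count, gives 7.38%. Thursday's and Saturday's change what is dissolved, and the count gives no figure for them.

The forecast, slightly above this reckoning, gave 3.8% (3% to 4.6%) and named Thursday's as the best change, with 13% (7.5% to 16.5%), on the view that “the rate looks about second order in dissolved starting material”.

The flask gives 4.04% of target, from these steps:

    starting material + enzyme → target + enzyme, rate k1*[starting material]^3*[enzyme]/(1 + ([starting material]/Kh1)^3) (27.0 mM, k = 7.90 × 10⁶ L³ mol⁻³ s⁻¹)
    solid substrate ⇌ starting material, rate k2*(cs2 - [starting material]) while solid is left; crystals form when [starting material] > cs2 (solubility = 11.0 mM, k = 0.0140 s⁻¹)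
    enzyme + target → spent catalyst (k = 0.630 L mol⁻¹ s⁻¹)

That is a turnover number of 404 in the flask, with 9.18 mM dissolved at 2.50 min. The best change is Thursday's, with 22.1% of target, a gain of 18 points. Its turnover number is 2210, or 5.47 times the flask's. The neighbour charged with 5.0 mM at the same loading has 0% solid left at 2.50 min and 4.94 mM dissolved, and with 1.15% of target its turnover number is 115.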